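**Retrosynthetic overview**

1. The target is a cyclol: a dibenzo[b,f]oxepine (rings A and B, oxepine with C10=C11) carrying a pyran (O1 on C10, C2, C3, C4 on C11) that is cis-fused to a cyclobutane (C3, C4, C4′, C3′) and a cyclopentane (C2, C3, C3′, C2′, C1′). The phenols are carried as methyl ethers and freed last; the prenyl group on ring A is put on by Negishi coupling at a chlorine handle.
2. Key disconnection (biomimetic and dynamic): C3–C3′ and C4–C4′, by an enantioselective radical-cation [2+2] cycloaddition of the racemic 2H-pyran that bears methyl and 4-methylpent-3-enyl on C2.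
3. Enabling feature: the O1–C2 bond next to the dienol ether O1–C10=C11–C4=C3 lets the pyran open and reclose (oxa-6π) through an achiral dienone, so C2 racemises. The C2 side chain holds C3′=C4′ in a 1,6-relationship to C3=C4, so that bonding C3–C3′ closes the cyclopentane and C4–C4′ the cyclobutane.
4. The pyran comes from Knoevenagel condensation/oxa-6π electrocyclisation of 2-chloro-3,7-dimethoxydibenzo[b,f]oxepin-10(11H)-one with citral. The oxepinone comes from Friedel–Crafts acylation of a 2-aryloxyphenylacetic acid made by Ullmann coupling.
5. Ring order: rings A and B (bought), oxepine, pyran, then cyclobutane and cyclopentane together in the last ring-forming step.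

Key step: step 5

Remark: the 2H-pyran and its ring-opened dienone are taken to be valence tautomers that interconvert at or below room temperature, so the pyran is handled as a configurationally labile racemate; which antipode of the chiral anion leads to the (2R) series is to be found by experiment.

**Route**

Step 1
Reactants: 1 (2-bromo-4-methoxyphenyl)acetic acid
Product: 2 (2-bromo-5-chloro-4-methoxyphenyl)acetic acid
Conditions: NCS (1.05 equiv), AcOH, 50 °C
Reagents that add atoms: N-chlorosuccinimide, O=C1CCC(=O)N1Cl
Why: Electrophilic aromatic chlorination ortho to OMe; of the two ortho sites C3 lies between Br and OMe, so C5 should react, and the chlorine (inert to copper catalysis and to strong acid) becomes the later anchor of the prenyl group.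

Step 2
Reactants: 2 (2-bromo-5-chloro-4-methoxyphenyl)acetic acid; 3 3-methoxyphenol
Product: 4 [5-chloro-4-methoxy-2-(3-methoxyphenoxy)phenyl]acetic acid
Conditions: CuI (10 mol%), N,N-dimethylglycine hydrochloride (30 mol%), Cs2CO3 (3 equiv), 1,4-dioxane, 100 °C; then aq. HCl
Reagents that add atoms: none
Why: Ullmann diaryl ether coupling; the C–Br bond ortho to the carboxylate side chain is far more reactive towards copper than the C–Cl bond, as in the established couplings of 2-bromophenylacetic acids with phenols.

Step 3
Reactants: 4 [5-chloro-4-methoxy-2-(3-methoxyphenoxy)phenyl]acetic acid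
Product: 5 2-chloro-3,7-dimethoxydibenzo[b,f]oxepin-10(11H)-one
Conditions: Eaton's reagent (P2O5 in MeSO3H), 40 °C
Reagents that add atoms: none
Why: Intramolecular Friedel–Crafts acylation; the acylium ion should attack ring B ortho to the ether oxygen and para to OMe (the site between the two oxygens is hindered), which closes the oxepinone with C10=O on ring B and the C11 methylene on ring A.

Step 4
Reactants: 5 2-chloro-3,7-dimethoxydibenzo[b,f]oxepin-10(11H)-one; 6 citral (geranial/neral mixture)
Product: 8 racemic 2H-pyran (2-methyl-2-(4-methylpent-3-en-1-yl)-2H-pyran fused through O1–C10 and C4–C11 to 2-chloro-3,7-dimethoxydibenzo[b,f]oxepine; C2 configurationally labile), via dienone 7 (not isolated)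
Conditions: pyrrolidine (30 mol%), AcOH (30 mol%), 4 Å molecular sieves, toluene, 50 °C
Reagents that add atoms: none
Why: Amine-catalysed Knoevenagel (aldol) condensation of the C11 methylene, which is both benzylic and alpha to C10=O, with the iminium ion of citral (1,2-addition, since the beta-carbon of the enal is fully substituted) should give dienone 7, whose oxa-6π electrocyclisation leads to the 2,2-disubstituted ring-fused 2H-pyran as the expected resting state; both isomers of citral converge, and C2 is formed racemic.

Step 5
Reactants: 8 racemic 2H-pyran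
Product: 9 (2R,3R,4R,3′S)-chloro cyclol dimethyl ether (8 with the new bonds C3–C3′ and C4–C4′; cyclobutane and cyclopentane cis-fused to the pyran)
Conditions: 9-aryl-thioxanthylium photo-oxidant paired with a confined chiral imidodiphosphorimidate (IDPi) anion (5 mol%), CH2Cl2, green LEDs (525 nm), 0 °C, argon
Reagents that add atoms: none
Why: Proposed new method: visible-light excitation of the thioxanthylium cation should oxidise the dienol ether O1–C10=C11–C4=C3 of 8, its most electron-rich π-system, to a radical cation held in an ion pair with the chiral anion; the C3′=C4′ alkene then adds through C3′ to C3, the resulting allyl radical/tertiary cation pair closes C4–C4′, and back electron transfer releases 9 and the catalyst. The closest known reaction types are the photoredox radical-cation [2+2] cycloaddition of electron-rich styrenes with alkenes, including its counter-anion-directed enantioselective form, and the photochemical chromene-to-cyclol [2+2] cycloaddition of cannabichromene-type compounds; neither has been run on a racemising 2H-pyran. The cyclopentane (C2, C3, C3′, C2′, C1′) closes 5-exo-trig in the first bond formation, and the cyclobutane (C3, C4, C4′, C3′) closes by 4-exo collapse of the 1,4-radical cation. C2 is set by the catalyst, which should let only the (2R)-pyran ion pair cyclise while the slow enantiomer returns to the pool by retro-oxa-6π opening to the achiral dienone 7 and reclosure (expected to be fast in the radical cation and thermal in neutral 8); C3, C4 and C3′ are then fixed by the substrate, because the two-carbon tether reaches only the face of C3=C4 on its own side and enforces the all-cis ring fusions. The step needs enantioselection coupled to racemisation (secured by the labile O1–C2 bond), oxidation at the diene in preference to the anisole rings (secured by its lower oxidation potential), and straight over crossed regiochemistry (secured by the 1,6-relationship of the two alkenes).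

Step 6
Reactants: 9 (2R,3R,4R,3′S)-chloro cyclol dimethyl ether
Product: 10 (2R,3R,4R,3′S)-prenyl cyclol dimethyl ether (9 with 3-methylbut-2-enyl in place of Cl on ring A)
Conditions: prenyl bromide, Zn dust, LiCl, THF, 0 °C; then 9, Pd(OAc)2 (2 mol%), CPhos (4 mol%), THF, rt to 40 °C
Reagents that add atoms: 3-methylbut-2-enylzinc bromide, CC(C)=CC[Zn]Br (made in the flask from prenyl bromide, CC(C)=CCBr, and zinc)
Why: Negishi cross-coupling at the only carbon–halogen bond; with CPhos the allylpalladium intermediate is expected to undergo reductive elimination at its unsubstituted terminus, giving the linear prenyl arene, and the neutral conditions leave the enol ether and all four stereocentres untouched.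

Step 7
Reactants: 10 (2R,3R,4R,3′S)-prenyl cyclol dimethyl ether
Product: 11 target CNP0185814.1, the (2R,3R,4R,3′S)-cyclol diphenol
Conditions: NaSEt (8 equiv), DMF, 130 °C; then aq. HCl to pH 5
Reagents that add atoms: none
Why: Nucleophilic (SN2) cleavage of both aryl methyl ethers by ethanethiolate at the methyl carbons; the medium stays basic, so the acid-labile enol ether and the ortho-prenyl phenol are not exposed to acid, the tertiary C2–O1 bond cannot be attacked, and no stereocentre is involved.

**Compound list**

1 | (2-bromo-4-methoxyphenyl)acetic acid | COc1ccc(CC(=O)O)c(Br)c1 | starting material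
2 | (2-bromo-5-chloro-4-methoxyphenyl)acetic acid | COc1cc(Br)c(CC(=O)O)cc1Cl | intermediate
3 | 3-methoxyphenol | COc1cccc(O)c1 | starting material
4 | [5-chloro-4-methoxy-2-(3-methoxyphenoxy)phenyl]acetic acid | COc1cccc(Oc2cc(OC)c(Cl)cc2CC(=O)O)c1 | intermediate
5 | 2-chloro-3,7-dimethoxydibenzo[b,f]oxepin-10(11H)-one | COc1ccc2c(c1)Oc1cc(OC)c(Cl)cc1CC2=O | intermediate
6 | citral (3,7-dimethylocta-2,6-dienal, mixture of geranial and neral) | CC(C)=CCCC(C)=CC=O | starting material
7 | dienone: 2-chloro-11-(3,7-dimethylocta-2,6-dien-1-ylidene)-3,7-dimethoxydibenzo[b,f]oxepin-10(11H)-one, mixture of geometric isomers, not isolated | COc1ccc2c(c1)Oc1cc(OC)c(Cl)cc1C(=CC=C(C)CCC=C(C)C)C2=O | intermediate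
8 | racemic 2H-pyran: 2-methyl-2-(4-methylpent-3-en-1-yl)-2H-pyran fused through O1–C10 and C4–C11 to 2-chloro-3,7-dimethoxydibenzo[b,f]oxepine, C2 labile | COc1ccc2c(c1)Oc1cc(OC)c(Cl)cc1C1=C2OC(C)(CCC=C(C)C)C=C1 | intermediate
9 | (2R,3R,4R,3′S)-chloro cyclol dimethyl ether: pyran of 8 cis-fused to cyclobutane (C3, C4, C4′ with two methyls, C3′) and cyclopentane (C2 with methyl, C3, C3′, C2′, C1′) | Clc1cc2c(cc1OC)Oc1cc(OC)ccc1C1=C2[C@@H]2[C@H]3[C@H](CC[C@@]3(C)O1)C2(C)C | intermediate
10 | (2R,3R,4R,3′S)-prenyl cyclol dimethyl ether: 9 with 3-methylbut-2-enyl in place of Cl | CC(C)=CCc1cc2c(cc1OC)Oc1cc(OC)ccc1C1=C2[C@@H]2[C@H]3[C@H](CC[C@@]3(C)O1)C2(C)C | intermediate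
11 | CNP0185814.1, the (2R,3R,4R,3′S)-cyclol diphenol: 10 with both OMe groups as OH | CC(C)=CCc1cc2c(cc1O)Oc1cc(O)ccc1C1=C2[C@@H]2[C@H]3[C@H](CC[C@@]3(C)O1)C2(C)C | target

**Step count and risks**

Total step count: 7. Longest linear sequence: 7 steps (1 to 11).

Steps most likely to fail:

1. Step 5 (proposed new method). The ion pair may discriminate the two faces poorly, racemisation of the pyran may be slower than cyclisation so that the step stalls as a kinetic resolution, or the ring-opened radical cation may be diverted into six-membered (citran-type) cyclisation. Fallback with known chemistry, setting out from 8: irradiation at 405 nm with thioxanthen-9-one (10 mol%) in degassed MeCN at room temperature, the triplet-sensitised intramolecular [2+2] photocycloaddition known for chromene-to-cyclol conversions, should give the racemic chloro cyclol dimethyl ether F1. Preparative chromatography on a chiral stationary phase (SFC, amylose tris(3,5-dimethylphenylcarbamate)) should then separate it into 9, where the route is rejoined, and the mirror-image chloro cyclol dimethyl ether F2, which is set aside; this path can deliver at most half of the material.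

2. Step 4. Condensation at C11 may be slow, citral may self-condense under amine catalysis, or the dienone–pyran equilibrium may lie less far on the pyran side than assumed. Fallback, setting out from 5 and 6: deprotonation of 5 with LiN(SiMe3)2 (THF, −78 °C) and 1,2-addition of the lithium enolate to 6 should give the beta-hydroxy ketone aldol adduct F3 as a diastereomer mixture. Treatment with MsCl and Et3N (CH2Cl2, 0 °C to rt) should form the methanesulfonate of the aldol adduct F4, which is not isolated and eliminates (E1cB) to dienone 7; this closes to 8, where the route is rejoined.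

3. Step 7. The second demethylation may remain incomplete, or the forcing nucleophilic conditions may degrade the product by thiol addition to or migration of the prenyl double bond, or by base-induced opening of the enol ether. Fallback by change of protecting groups, setting out from 5: BBr3 (CH2Cl2, −78 to 0 °C) should give the diol ketone F5, and TBSCl/imidazole (DMF, rt) the bis-silyl ketone F6. The chemistry of steps 4 to 6 is then run in this series: condensation with 6 gives the bis-silyl dienone F7 (not isolated) and the racemic bis-silyl 2H-pyran F8, the cycloaddition gives the bis-silyl chloro cyclol F9, and the Negishi coupling gives the bis-silyl prenyl cyclol F10. Desilylation with TBAF/AcOH (THF, 0 °C) should then give 11, where the route is rejoined, without any step at high temperature after the cycloaddition.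

**Further compounds**

F1 | step 5 | racemic chloro cyclol dimethyl ether (9 and its mirror image in equal parts) | Clc1cc2c(cc1OC)Oc1cc(OC)ccc1C1=C2[C@@H]2[C@H]3[C@H](CC[C@@]3(C)O1)C2(C)C.Clc1cc2c(cc1OC)Oc1cc(OC)ccc1C1=C2[C@H]2[C@@H]3[C@@H](CC[C@]3(C)O1)C2(C)C
F2 | step 5 | mirror-image chloro cyclol dimethyl ether, (2S,3S,4S,3′R) | Clc1cc2c(cc1OC)Oc1cc(OC)ccc1C1=C2[C@H]2[C@@H]3[C@@H](CC[C@]3(C)O1)C2(C)C
F3 | step 4 | aldol adduct: 2-chloro-11-(1-hydroxy-3,7-dimethylocta-2,6-dien-1-yl)-3,7-dimethoxydibenzo[b,f]oxepin-10(11H)-one, diastereomer mixture, configurations not defined | COc1ccc2c(c1)Oc1cc(OC)c(Cl)cc1C(C(O)C=C(C)CCC=C(C)C)C2=O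
F4 | step 4 | methanesulfonate of the aldol adduct, not isolated, configurations not defined | COc1ccc2c(c1)Oc1cc(OC)c(Cl)cc1C(C(OS(C)(=O)=O)C=C(C)CCC=C(C)C)C2=O
F5 | step 7 | diol ketone: 2-chloro-3,7-dihydroxydibenzo[b,f]oxepin-10(11H)-one | Oc1ccc2c(c1)Oc1cc(O)c(Cl)cc1CC2=O
F6 | step 7 | bis-silyl ketone: 2-chloro-3,7-bis(tert-butyldimethylsilyloxy)dibenzo[b,f]oxepin-10(11H)-one | CC(C)(C)[Si](C)(C)Oc1ccc2c(c1)Oc1cc(O[Si](C)(C)C(C)(C)C)c(Cl)cc1CC2=O
F7 | step 7 | bis-silyl dienone, not isolated, mixture of geometric isomers | CC(C)(C)[Si](C)(C)Oc1ccc2c(c1)Oc1cc(O[Si](C)(C)C(C)(C)C)c(Cl)cc1C(=CC=C(C)CCC=C(C)C)C2=O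
F8 | step 7 | racemic bis-silyl 2H-pyran (8 with OTBS in place of both OMe) | CC(C)(C)[Si](C)(C)Oc1ccc2c(c1)Oc1cc(O[Si](C)(C)C(C)(C)C)c(Cl)cc1C1=C2OC(C)(CCC=C(C)C)C=C1
F9 | step 7 | (2R,3R,4R,3′S)-bis-silyl chloro cyclol (9 with OTBS in place of both OMe) | Clc1cc2c(cc1O[Si](C)(C)C(C)(C)C)Oc1cc(O[Si](C)(C)C(C)(C)C)ccc1C1=C2[C@@H]2[C@H]3[C@H](CC[C@@]3(C)O1)C2(C)C
F10 | step 7 | (2R,3R,4R,3′S)-bis-silyl prenyl cyclol (10 with OTBS in place of both OMe) | CC(C)=CCc1cc2c(cc1O[Si](C)(C)C(C)(C)C)Oc1cc(O[Si](C)(C)C(C)(C)C)ccc1C1=C2[C@@H]2[C@H]3[C@H](CC[C@@]3(C)O1)C2(C)C
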